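Ring C of the lower flavan unit is disconnected across C4–C3 and O1–C2. Both bonds form in one inverse-electron-demand hetero-Diels–Alder reaction between an ortho-quinone methide (O1=C8a–C4a=C4H2), released from a salicyl alcohol on ring A that already carries the chalcan unit at C8, and the Z enol gallate of 3,4,5-tris(benzyloxy)phenylacetaldehyde. The step exploits the cis relation of the C2 aryl group and the C3 gallate (Z geometry transferred suprafacially) and delivers the ester ready-made. The chalcan stereocentres C1' and C2' come earlier from a cis-epoxide opened with inversion by a phloroglucinol nucleophile; global hydrogenolysis ends the route.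

Key step: step 11

Remark: flavan numbering is used for the lower unit (O1, C2, C3, C4, C4a, C5 to C8, C8a) and C1', C2', C3' for the chalcan chain (C1' is the diarylmethine carbon); compounds 1, 3, 5 and 11 are taken as purchasable; the catalyst antipode in step 7 is assigned by analogy, that in step 11 is chosen so that 16 is formed, and both would be confirmed on the first run.

Step 1
Reactants: 1 3,4,5-tris(benzyloxy)benzaldehyde
Product: 2 5-ethynyl-1,2,3-tris(benzyloxy)benzene
Conditions: Ohira–Bestmann reagent, K2CO3, MeOH/THF, 0 °C → rt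
Reagents that add atoms: Ohira–Bestmann reagent, dimethyl (1-diazo-2-oxopropyl)phosphonate, COP(=O)(OC)C(=[N+]=[N-])C(C)=O
Why: Seyferth–Gilbert homologation under Ohira–Bestmann conditions turns the non-enolisable aryl aldehyde into the terminal alkyne through a diazoalkene that loses N2.

Step 2
Reactants: 2 5-ethynyl-1,2,3-tris(benzyloxy)benzene; 3 3,4,5-tris(benzyloxy)benzoic acid
Product: 4 (Z)-2-[3,4,5-tris(benzyloxy)phenyl]ethenyl 3,4,5-tris(benzyloxy)benzoate
Conditions: Ru(2-methylallyl)2[Ph2P(CH2)4PPh2] (3 mol %), PhMe, 65 °C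
Reagents that add atoms: none
Why: Anti-Markovnikov hydro-oxycarbonylation of a terminal alkyne through a vinylidene on the divalent ruthenium bis(allyl) diphosphine catalyst is a known route to (Z)-enol esters and fixes the alkene geometry that step 11 turns into the cis C2/C3 relation.

Step 3
Reactants: 5 2,4,6-trihydroxybenzaldehyde
Product: 6 2,4,6-tris(benzyloxy)benzaldehyde
Conditions: BnBr (3.6 equiv), K2CO3, DMF, 60 °C
Reagents that add atoms: benzyl bromide, BrCc1ccccc1
Why: Williamson etherification of all three phenols, the chelated ortho hydroxyl included under forcing conditions.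

Step 4
Reactants: 2 5-ethynyl-1,2,3-tris(benzyloxy)benzene; 6 2,4,6-tris(benzyloxy)benzaldehyde
Product: 7 rac-1-[2,4,6-tris(benzyloxy)phenyl]-3-[3,4,5-tris(benzyloxy)phenyl]prop-2-yn-1-ol
Conditions: n-BuLi, THF, −78 °C; then 6, −78 → 0 °C; H2O
Reagents that add atoms: none
Why: 1,2-Addition of the lithium acetylide to the aldehyde; the carbinol centre is left racemic because step 5 removes it.

Step 5
Reactants: 7 rac-1-[2,4,6-tris(benzyloxy)phenyl]-3-[3,4,5-tris(benzyloxy)phenyl]prop-2-yn-1-ol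
Product: 8 1,2,3-tris(benzyloxy)-5-{3-[2,4,6-tris(benzyloxy)phenyl]prop-1-yn-1-yl}benzene
Conditions: Et3SiH, CF3CO2H, CH2Cl2, −40 °C
Reagents that add atoms: none
Why: Ionic hydrogenation, in which the cation stabilised by both the alkyne and the 2,4,6-trialkoxyphenyl ring takes hydride at its benzylic carbon and the carbinol centre disappears.

Step 6
Reactants: 8 1,2,3-tris(benzyloxy)-5-{3-[2,4,6-tris(benzyloxy)phenyl]prop-1-yn-1-yl}benzene
Product: 9 (Z)-1-[3,4,5-tris(benzyloxy)phenyl]-3-[2,4,6-tris(benzyloxy)phenyl]prop-1-ene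
Conditions: H2 (1 atm), Pd/CaCO3 poisoned with Pb(OAc)2, quinoline, EtOAc, rt
Reagents that add atoms: none
Why: Lindlar semi-hydrogenation delivers H2 syn to give the Z alkene, and the poisoned catalyst should leave the benzyl ethers intact.

Step 7
Reactants: 9 (Z)-1-[3,4,5-tris(benzyloxy)phenyl]-3-[2,4,6-tris(benzyloxy)phenyl]prop-1-ene
Product: 10 (2R,3S)-2-[2,4,6-tris(benzyloxy)benzyl]-3-[3,4,5-tris(benzyloxy)phenyl]oxirane (cis)
Conditions: (S,S)-(salen)MnCl [salen = N,N'-bis(3,5-di-tert-butylsalicylidene)cyclohexane-1,2-diamine dianion] (5 mol %), mCPBA, NMO, CH2Cl2, −78 °C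
Reagents that add atoms: mCPBA, 3-chloroperoxybenzoic acid, OOC(=O)c1cccc(Cl)c1
Why: Jacobsen epoxidation of a cis-β-substituted styrene, in which the oxo species from the trivalent manganese salen complex selects one enantioface and sets both epoxide carbons (aryl-bearing carbon S, benzyl-bearing carbon R) by analogy with cis-β-methylstyrene.

Step 8
Reactants: 10 (2R,3S)-2-[2,4,6-tris(benzyloxy)benzyl]-3-[3,4,5-tris(benzyloxy)phenyl]oxirane; 11 3,5-bis(benzyloxy)phenol
Product: 12 3,5-bis(benzyloxy)-2-{(1S,2R)-2-hydroxy-1-[3,4,5-tris(benzyloxy)phenyl]-3-[2,4,6-tris(benzyloxy)phenyl]propyl}phenol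
Conditions: 11 (3 equiv), (CF3)2CHOH/CH2Cl2 (1:1), 0 °C → rt
Reagents that add atoms: none
Why: Fluoroalcohol-promoted Friedel–Crafts alkylation, in which the hydrogen-bond-activated epoxide is opened at its benzylic carbon by the less hindered ortho carbon of the phenol in an SN2-type event, so that inversion sets C1' as S beside the untouched C2' (R).

Step 9
Reactants: 12 3,5-bis(benzyloxy)-2-{(1S,2R)-2-hydroxy-1-[3,4,5-tris(benzyloxy)phenyl]-3-[2,4,6-tris(benzyloxy)phenyl]propyl}phenol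
Product: 13 4,6-bis(benzyloxy)-2-hydroxy-3-{(1S,2R)-2-hydroxy-1-[3,4,5-tris(benzyloxy)phenyl]-3-[2,4,6-tris(benzyloxy)phenyl]propyl}benzaldehyde
Conditions: (CH2O)n, MgCl2, Et3N, THF, reflux
Reagents that add atoms: paraformaldehyde (as formaldehyde), C=O
Why: Magnesium-mediated ortho-formylation (Casnati–Skattebøl), in which the magnesium phenoxide delivers formaldehyde only to the one free ortho carbon and a second formaldehyde oxidises the benzylic alkoxide to the aldehyde.

Step 10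
Reactants: 13 4,6-bis(benzyloxy)-2-hydroxy-3-{(1S,2R)-2-hydroxy-1-[3,4,5-tris(benzyloxy)phenyl]-3-[2,4,6-tris(benzyloxy)phenyl]propyl}benzaldehyde
Product: 14 3,5-bis(benzyloxy)-2-(hydroxymethyl)-6-{(1S,2R)-2-hydroxy-1-[3,4,5-tris(benzyloxy)phenyl]-3-[2,4,6-tris(benzyloxy)phenyl]propyl}phenol
Conditions: NaBH4, THF/MeOH, 0 °C; pH 7 work-up
Reagents that add atoms: none
Why: Borohydride reduction of the salicylaldehyde gives the ortho-hydroxybenzyl alcohol without touching a stereocentre; the labile product is used at once.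

Step 11
Reactants: 14 3,5-bis(benzyloxy)-2-(hydroxymethyl)-6-{(1S,2R)-2-hydroxy-1-[3,4,5-tris(benzyloxy)phenyl]-3-[2,4,6-tris(benzyloxy)phenyl]propyl}phenol; 4 (Z)-2-[3,4,5-tris(benzyloxy)phenyl]ethenyl 3,4,5-tris(benzyloxy)benzoate
Product: 16 (2R,3R)-5,7-bis(benzyloxy)-8-{(1S,2R)-2-hydroxy-1-[3,4,5-tris(benzyloxy)phenyl]-3-[2,4,6-tris(benzyloxy)phenyl]propyl}-2-[3,4,5-tris(benzyloxy)phenyl]chroman-3-yl 3,4,5-tris(benzyloxy)benzoate, via ortho-quinone methide 15 (not isolated)
Conditions: 4 (3 equiv), TRIP [3,3'-bis(2,4,6-triisopropylphenyl)-1,1'-binaphthyl-2,2'-diyl hydrogen phosphate] (10 mol %, the enantiomer required for the 2R,3R chroman), 5 Å MS, PhMe, −20 °C, 14 added over 6 h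
Reagents that add atoms: none
Why: Proposed new method: the chiral phosphoric acid ionises the benzylic hydroxyl of 14 to the hydrogen-bonded ortho-quinone methide 15 (heterodiene O1=C8a–C4a=C4H2), which adds across the Z enol gallate 4 in an inverse-electron-demand hetero-Diels–Alder reaction, the closest known reaction type being the thermal and chiral-Brønsted-acid-catalysed [4+2] cycloaddition of ortho-quinone methides with styrenes to 2-arylchromans, not yet shown for a β-acyloxystyrene. Ring C closes by this intermolecular [4+2] mode, asynchronous but suprafacial, with the C4–C3 bond in advance of the O1–C2 bond. Regiochemistry follows the styrene-type polarisation of 4: the acyloxy-bearing carbon is the nucleophilic end and joins C4, while the benzylic carbon, whose positive character the aryl group stabilises far better than the cross-conjugated ester oxygen, joins O1. C2 and C3 are created together: their cis relation is the Z geometry of 4 carried through the suprafacial addition, and their absolute sense (2R,3R) is set by the face of 15 that the phosphate bound to the quinone methide oxygen leaves open, the catalyst antipode being chosen for that sense and expected to match the bias of the C1' centre at C8. The step needs the alkene of 4 to win over arene carbons as the partner of 15, which is secured because C8 is already occupied by the chalcan unit, every remaining CH of the phloroglucinol rings lies between two benzyloxy groups, and 14 is added slowly to an excess of 4.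

Step 12
Reactants: 16 (2R,3R)-5,7-bis(benzyloxy)-8-{(1S,2R)-2-hydroxy-1-[3,4,5-tris(benzyloxy)phenyl]-3-[2,4,6-tris(benzyloxy)phenyl]propyl}-2-[3,4,5-tris(benzyloxy)phenyl]chroman-3-yl 3,4,5-tris(benzyloxy)benzoate; 3 3,4,5-tris(benzyloxy)benzoic acid
Product: 17 (2R,3R)-5,7-bis(benzyloxy)-8-{(1S,2R)-2-[3,4,5-tris(benzyloxy)benzoyloxy]-1-[3,4,5-tris(benzyloxy)phenyl]-3-[2,4,6-tris(benzyloxy)phenyl]propyl}-2-[3,4,5-tris(benzyloxy)phenyl]chroman-3-yl 3,4,5-tris(benzyloxy)benzoate
Conditions: 3 (2 equiv), EDC·HCl, DMAP, CH2Cl2, rt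
Reagents that add atoms: none
Why: Steglich esterification of the only free hydroxyl, the C2' secondary alcohol, installs the second gallate with retention at C2'.

Step 13
Reactants: 17 (2R,3R)-5,7-bis(benzyloxy)-8-{(1S,2R)-2-[3,4,5-tris(benzyloxy)benzoyloxy]-1-[3,4,5-tris(benzyloxy)phenyl]-3-[2,4,6-tris(benzyloxy)phenyl]propyl}-2-[3,4,5-tris(benzyloxy)phenyl]chroman-3-yl 3,4,5-tris(benzyloxy)benzoate
Product: 18 CNP0155034.1, (2R,3R)-5,7-dihydroxy-8-[(1S,2R)-2-(3,4,5-trihydroxybenzoyloxy)-1-(3,4,5-trihydroxyphenyl)-3-(2,4,6-trihydroxyphenyl)propyl]-2-(3,4,5-trihydroxyphenyl)chroman-3-yl 3,4,5-trihydroxybenzoate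
Conditions: H2 (1 atm), Pd(OH)2/C, THF/MeOH, rt
Reagents that add atoms: none
Why: Hydrogenolysis of the seventeen benzyl ethers under neutral conditions should leave the two benzoate esters, the diarylmethine C1' and the chroman C2–O1 bond intact.

Compound list
1 | 3,4,5-tris(benzyloxy)benzaldehyde | O=Cc1cc(OCc2ccccc2)c(OCc2ccccc2)c(OCc2ccccc2)c1 | starting material
2 | 5-ethynyl-1,2,3-tris(benzyloxy)benzene | C#Cc1cc(OCc2ccccc2)c(OCc2ccccc2)c(OCc2ccccc2)c1 | intermediate
3 | 3,4,5-tris(benzyloxy)benzoic acid | OC(=O)c1cc(OCc2ccccc2)c(OCc2ccccc2)c(OCc2ccccc2)c1 | starting material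
4 | (Z)-2-[3,4,5-tris(benzyloxy)phenyl]ethenyl 3,4,5-tris(benzyloxy)benzoate | O=C(O/C=C\c1cc(OCc2ccccc2)c(OCc2ccccc2)c(OCc2ccccc2)c1)c1cc(OCc2ccccc2)c(OCc2ccccc2)c(OCc2ccccc2)c1 | intermediate
5 | 2,4,6-trihydroxybenzaldehyde | O=Cc1c(O)cc(O)cc1O | starting material
6 | 2,4,6-tris(benzyloxy)benzaldehyde | O=Cc1c(OCc2ccccc2)cc(OCc2ccccc2)cc1OCc2ccccc2 | intermediate
7 | rac-1-[2,4,6-tris(benzyloxy)phenyl]-3-[3,4,5-tris(benzyloxy)phenyl]prop-2-yn-1-ol | OC(C#Cc1cc(OCc2ccccc2)c(OCc2ccccc2)c(OCc2ccccc2)c1)c1c(OCc2ccccc2)cc(OCc2ccccc2)cc1OCc2ccccc2 | intermediate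
8 | 1,2,3-tris(benzyloxy)-5-{3-[2,4,6-tris(benzyloxy)phenyl]prop-1-yn-1-yl}benzene | C(C#Cc1cc(OCc2ccccc2)c(OCc2ccccc2)c(OCc2ccccc2)c1)c1c(OCc2ccccc2)cc(OCc2ccccc2)cc1OCc2ccccc2 | intermediate
9 | (Z)-1-[3,4,5-tris(benzyloxy)phenyl]-3-[2,4,6-tris(benzyloxy)phenyl]prop-1-ene | C(/C=C\c1cc(OCc2ccccc2)c(OCc2ccccc2)c(OCc2ccccc2)c1)c1c(OCc2ccccc2)cc(OCc2ccccc2)cc1OCc2ccccc2 | intermediate
10 | (2R,3S)-2-[2,4,6-tris(benzyloxy)benzyl]-3-[3,4,5-tris(benzyloxy)phenyl]oxirane (cis-epoxide) | c1(cc(OCc2ccccc2)c(OCc2ccccc2)c(OCc2ccccc2)c1)[C@@H]1O[C@@H]1Cc1c(OCc2ccccc2)cc(OCc2ccccc2)cc1OCc2ccccc2 | intermediate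
11 | 3,5-bis(benzyloxy)phenol | Oc1cc(OCc2ccccc2)cc(OCc2ccccc2)c1 | starting material
12 | 3,5-bis(benzyloxy)-2-{(1S,2R)-2-hydroxy-1-[3,4,5-tris(benzyloxy)phenyl]-3-[2,4,6-tris(benzyloxy)phenyl]propyl}phenol | O[C@H](Cc1c(OCc2ccccc2)cc(OCc2ccccc2)cc1OCc2ccccc2)[C@@H](c1cc(OCc2ccccc2)c(OCc2ccccc2)c(OCc2ccccc2)c1)c1c(OCc2ccccc2)cc(OCc2ccccc2)cc1O | intermediate
13 | 4,6-bis(benzyloxy)-2-hydroxy-3-{(1S,2R)-2-hydroxy-1-[3,4,5-tris(benzyloxy)phenyl]-3-[2,4,6-tris(benzyloxy)phenyl]propyl}benzaldehyde | O[C@H](Cc1c(OCc2ccccc2)cc(OCc2ccccc2)cc1OCc2ccccc2)[C@@H](c1cc(OCc2ccccc2)c(OCc2ccccc2)c(OCc2ccccc2)c1)c1c(OCc2ccccc2)cc(OCc2ccccc2)c(C=O)c1O | intermediate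
14 | 3,5-bis(benzyloxy)-2-(hydroxymethyl)-6-{(1S,2R)-2-hydroxy-1-[3,4,5-tris(benzyloxy)phenyl]-3-[2,4,6-tris(benzyloxy)phenyl]propyl}phenol | O[C@H](Cc1c(OCc2ccccc2)cc(OCc2ccccc2)cc1OCc2ccccc2)[C@@H](c1cc(OCc2ccccc2)c(OCc2ccccc2)c(OCc2ccccc2)c1)c1c(OCc2ccccc2)cc(OCc2ccccc2)c(CO)c1O | intermediate
15 | 3,5-bis(benzyloxy)-6-methylidene-2-{(1S,2R)-2-hydroxy-1-[3,4,5-tris(benzyloxy)phenyl]-3-[2,4,6-tris(benzyloxy)phenyl]propyl}cyclohexa-2,4-dien-1-one (ortho-quinone methide) | O[C@H](Cc1c(OCc2ccccc2)cc(OCc2ccccc2)cc1OCc2ccccc2)[C@@H](c1cc(OCc2ccccc2)c(OCc2ccccc2)c(OCc2ccccc2)c1)C1=C(OCc2ccccc2)C=C(OCc2ccccc2)C(=C)C1=O | intermediate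
16 | (2R,3R)-5,7-bis(benzyloxy)-8-{(1S,2R)-2-hydroxy-1-[3,4,5-tris(benzyloxy)phenyl]-3-[2,4,6-tris(benzyloxy)phenyl]propyl}-2-[3,4,5-tris(benzyloxy)phenyl]chroman-3-yl 3,4,5-tris(benzyloxy)benzoate | O[C@H](Cc1c(OCc3ccccc3)cc(OCc3ccccc3)cc1OCc3ccccc3)[C@@H](c1cc(OCc3ccccc3)c(OCc3ccccc3)c(OCc3ccccc3)c1)c1c(OCc3ccccc3)cc(OCc3ccccc3)c2c1O[C@H](c1cc(OCc3ccccc3)c(OCc3ccccc3)c(OCc3ccccc3)c1)[C@H](OC(=O)c1cc(OCc3ccccc3)c(OCc3ccccc3)c(OCc3ccccc3)c1)C2 | intermediate
17 | (2R,3R)-5,7-bis(benzyloxy)-8-{(1S,2R)-2-[3,4,5-tris(benzyloxy)benzoyloxy]-1-[3,4,5-tris(benzyloxy)phenyl]-3-[2,4,6-tris(benzyloxy)phenyl]propyl}-2-[3,4,5-tris(benzyloxy)phenyl]chroman-3-yl 3,4,5-tris(benzyloxy)benzoate (heptadeca-O-benzyl target) | O=C(O[C@H](Cc1c(OCc3ccccc3)cc(OCc3ccccc3)cc1OCc3ccccc3)[C@@H](c1cc(OCc3ccccc3)c(OCc3ccccc3)c(OCc3ccccc3)c1)c1c(OCc3ccccc3)cc(OCc3ccccc3)c2c1O[C@H](c1cc(OCc3ccccc3)c(OCc3ccccc3)c(OCc3ccccc3)c1)[C@H](OC(=O)c1cc(OCc3ccccc3)c(OCc3ccccc3)c(OCc3ccccc3)c1)C2)c1cc(OCc3ccccc3)c(OCc3ccccc3)c(OCc3ccccc3)c1 | intermediate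
18 | CNP0155034.1, (2R,3R)-5,7-dihydroxy-8-[(1S,2R)-2-(3,4,5-trihydroxybenzoyloxy)-1-(3,4,5-trihydroxyphenyl)-3-(2,4,6-trihydroxyphenyl)propyl]-2-(3,4,5-trihydroxyphenyl)chroman-3-yl 3,4,5-trihydroxybenzoate | O=C(O[C@H](Cc1c(O)cc(O)cc1O)[C@@H](c1cc(O)c(O)c(O)c1)c1c(O)cc(O)c2c1O[C@H](c1cc(O)c(O)c(O)c1)[C@H](OC(=O)c1cc(O)c(O)c(O)c1)C2)c1cc(O)c(O)c(O)c1 | target

Total step count: 13. Longest linear sequence: 11 steps (1 → 2 → 7 → 8 → 9 → 10 → 12 → 13 → 14 → 16 → 17 → 18).

Steps most likely to fail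

Step 11 (proposed new method). The phosphate may discriminate poorly between the two faces of the quinone methide, or work against the bias of the C1' centre. The cycloaddition may also turn stepwise, so that rotation in a benzylic cation erodes the cis C2/C3 relation. Finally, the quinone methide may condense with itself faster than it is trapped by the sluggish enol ester. The fallback uses known chemistry and takes ring C from the chiral pool instead of building it. Commercial (−)-epigallocatechin gallate would be exhaustively benzylated (BnBr, K2CO3, DMF) to octa-O-benzyl-(−)-epigallocatechin gallate F1. Its ring A would then open epoxide 10 under the fluoroalcohol conditions of step 8; benzylated flavan-3-ol nucleophiles react at C8 in preference to C6, as in 4→8 couplings of proanthocyanidin chemistry. The fallback sets out from 10 and comes back to the route at 16, after which steps 12 and 13 follow unchanged.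

Step 8. The epoxide may ionise before the arene attacks, which would scramble C1'. It may also rearrange by hydride shift to the benzyl ketone (Meinwald rearrangement), or be attacked through C4 or the oxygen of the phenol. The fallback replaces the Friedel–Crafts event by a carbanion opening. Phenol 11 would be protected (MOMCl, i-Pr2NEt) as 1,3-bis(benzyloxy)-5-(methoxymethoxy)benzene F2. Directed ortho-metalation (n-BuLi, THF, 0 °C, the acetal directing between itself and one benzyloxy group) would give [2,4-bis(benzyloxy)-6-(methoxymethoxy)phenyl]lithium F3. In the presence of BF3·OEt2 at −78 °C this would open 10 at the benzylic carbon with inversion to give 3,5-bis(benzyloxy)-2-{(1S,2R)-2-hydroxy-1-[3,4,5-tris(benzyloxy)phenyl]-3-[2,4,6-tris(benzyloxy)phenyl]propyl}phenyl methoxymethyl ether F4. Mild acid methanolysis (HCl, MeOH/THF) would then free the phenol. The fallback sets out from 10 and 11 and comes back to the route at 12.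

Step 7. Oxygen transfer from the manganese oxo species is stepwise, so rotation in the radical intermediate may leak to the trans-epoxide (the source of the C1' epimer), and the bulky benzylic substituent may lower enantioface discrimination. The fallback changes the oxidant class to a concerted oxygen-atom transfer from a chiral dioxirane. This is the Shi epoxidation with the D- or L-glucose-derived oxazolidinone ketone designed for cis-alkenes (enantiomer chosen to give 10; Oxone, K2CO3 buffer, DME/H2O, 0 °C), which is stereospecific for the alkene geometry. It sets out from 9 and comes back to the route at 10; no new compound arises (entry F0).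

Further compounds
F1 | step 11 | octa-O-benzyl-(−)-epigallocatechin gallate, (2R,3R)-5,7-bis(benzyloxy)-2-[3,4,5-tris(benzyloxy)phenyl]chroman-3-yl 3,4,5-tris(benzyloxy)benzoate | c1c(OCc3ccccc3)cc(OCc3ccccc3)c2c1O[C@H](c1cc(OCc3ccccc3)c(OCc3ccccc3)c(OCc3ccccc3)c1)[C@H](OC(=O)c1cc(OCc3ccccc3)c(OCc3ccccc3)c(OCc3ccccc3)c1)C2
F2 | step 8 | 1,3-bis(benzyloxy)-5-(methoxymethoxy)benzene | COCOc1cc(OCc2ccccc2)cc(OCc2ccccc2)c1
F3 | step 8 | [2,4-bis(benzyloxy)-6-(methoxymethoxy)phenyl]lithium | [Li]c1c(OCOC)cc(OCc2ccccc2)cc1OCc2ccccc2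
F4 | step 8 | 3,5-bis(benzyloxy)-2-{(1S,2R)-2-hydroxy-1-[3,4,5-tris(benzyloxy)phenyl]-3-[2,4,6-tris(benzyloxy)phenyl]propyl}phenyl methoxymethyl ether | O[C@H](Cc1c(OCc2ccccc2)cc(OCc2ccccc2)cc1OCc2ccccc2)[C@@H](c1cc(OCc2ccccc2)c(OCc2ccccc2)c(OCc2ccccc2)c1)c1c(OCc2ccccc2)cc(OCc2ccccc2)cc1OCOC
F0 | step 7 | none | none
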